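**Plan**
- Retrosynthesis: remove the C8 acetate (C–O bond, made with inversion) and the C10 vinyl group (conjugate addition), leaving a lactone-fused 3-methylcyclohexenone; cut its C8–C9 and C5–C6 bonds together in one [3+3] operation.
- Enabling feature: on the γ-lactone ring, the acetal carbon C6 (latent oxocarbenium) and the acyl carbon C8 both sit on C7 and form a 1,3-dielectrophile; C9 and C5, flanking C10, are the two nucleophilic termini of a 1,5-bis(silyl)-2,4-dimethylpentadiene.
- Forward: the bis-silane in 2 steps; the lactone acid from furfural and (+)-menthol via tandem dithiane addition/methylation, C11 hydroxylation, angeloylation and unmasking of C8.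
- Key event: the acid chloride acylates C9, then C5 closes onto C6, building the cyclohexenone on the existing lactone (cis-fused).
- Endgame: vinyl conjugate addition (C10), hydride reduction (C8), Mitsunobu acetate with inversion.
- Stereochemistry: (+)-menthol fixes the C6 acetal; this sets C7 (anti addition), then C11 (anti hydroxylation), C6 (tether), C5 (convex face), C10 (anti to C5) and C8 (convex hydride, then inversion).

Key step: step 10

Remark: elemane numbering is used throughout (C5 bears the 2-propenyl group, C6 the lactone oxygen, C8 the acetate, C10 is quaternary, C11/C12 are the lactone α-carbon and carbonyl; β = face of the C10 methyl group), and hydride attack in step 12 is assumed to occur from the convex β-face.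

**Step 1**
Reactants: 1 2,4-dimethylpenta-1,3-diene
Product: 3 trimethyl(2,4-dimethylpenta-2,4-dien-1-yl)silane, via pentadienylpotassium 2 (not isolated)
Conditions: n-BuLi, KOt-Bu, THF/hexane, −78 → −20 °C; then Me3SiCl, −78 °C → rt
Reagents that add atoms: chlorotrimethylsilane, C[Si](C)(C)Cl
Why: Metalation–silylation: the n-BuLi/KOt-Bu superbase should remove an allylic methyl proton to give the symmetrical pentadienyl anion 2, which is silylated at a terminal carbon.

**Step 2**
Reactants: 3 trimethyl(2,4-dimethylpenta-2,4-dien-1-yl)silane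
Product: 5 1,5-bis(trimethylsilyl)-2,4-dimethylpenta-1,3-diene, via silylpentadienylpotassium 4 (not isolated)
Conditions: n-BuLi, KOt-Bu, THF, −78 → −30 °C; then Me3SiCl, −78 °C → rt
Reagents that add atoms: chlorotrimethylsilane, C[Si](C)(C)Cl
Why: A second metalation–silylation at the CH2 flanked by silicon and the diene gives anion 4, which should be silylated at the remote terminus; the double-bond geometries of 5 do not matter because both are reset in step 10.

**Step 3**
Reactants: 6 furfural
Product: 7 5-hydroxyfuran-2(5H)-one (racemic)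
Conditions: O2, hν (visible), rose bengal (cat.), MeOH, rt
Reagents that add atoms: dioxygen, O=O
Why: Dye-sensitised photooxygenation: singlet oxygen adds across the furan ring and methanolysis expels the formyl carbon as methyl formate, leaving the γ-hydroxybutenolide.

**Step 4**
Reactants: 7 5-hydroxyfuran-2(5H)-one; 8 (+)-menthol
Product: 9 (5S)-5-[(1S,2R,5S)-menthyloxy]furan-2(5H)-one
Conditions: camphorsulfonic acid (cat.), toluene, reflux (water separator); crystallisation from light petroleum, mother liquor re-equilibrated with acid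
Reagents that add atoms: none
Why: Acid-catalysed acetalisation gives both C6 epimers, which interconvert under acid, so crystallisation is expected to drain the mixture into the (5S) epimer (crystallisation-induced diastereomer transformation); this fixes the absolute configuration of the route.

**Step 5**
Reactants: 10 1,3-dithiane; 9 (5S)-5-[(1S,2R,5S)-menthyloxy]furan-2(5H)-one
Product: 13 (3S,4S,5S)-4-(1,3-dithian-2-yl)-3-methyl-5-[(1S,2R,5S)-menthyloxy]oxolan-2-one (all-trans), via 2-lithio-1,3-dithiane 11 (not isolated), via lithium enolate 12 (not isolated)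
Conditions: n-BuLi, THF, −30 °C; then 9, −78 °C; then MeI, DMPU, −78 → −20 °C
Reagents that add atoms: iodomethane, CI
Why: Tandem Michael addition–enolate alkylation: 11 should add to C7 anti to the menthyloxy group, and enolate 12 is methylated anti to the new dithianyl group.

**Step 6**
Reactants: 13 (3S,4S,5S)-4-(1,3-dithian-2-yl)-3-methyl-5-[(1S,2R,5S)-menthyloxy]oxolan-2-one
Product: 15 (3S,4S,5S)-4-(1,3-dithian-2-yl)-3-hydroxy-3-methyl-5-[(1S,2R,5S)-menthyloxy]oxolan-2-one, via potassium enolate 14 (not isolated)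
Conditions: KN(SiMe3)2, THF, −78 °C; then 2-(phenylsulfonyl)-3-phenyloxaziridine, −78 °C; AcOH quench
Reagents that add atoms: 2-(phenylsulfonyl)-3-phenyloxaziridine, O=S(=O)(N1OC1c1ccccc1)c1ccccc1
Why: Enolate hydroxylation with an N-sulfonyloxaziridine: the planar enolate 14 should be oxidised on the face anti to the adjacent dithianyl group, setting C11 with OH trans to the C7 substituent; at −78 °C the enolate should react much faster than the thioacetal sulfur.

**Step 7**
Reactants: 15 (3S,4S,5S)-4-(1,3-dithian-2-yl)-3-hydroxy-3-methyl-5-[(1S,2R,5S)-menthyloxy]oxolan-2-one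
Product: 17 (3S,4S,5S)-4-(1,3-dithian-2-yl)-3-methyl-5-[(1S,2R,5S)-menthyloxy]-2-oxooxolan-3-yl (2Z)-2-methylbut-2-enoate, via lithium alkoxide 16 (not isolated)
Conditions: LiN(SiMe3)2, THF, −78 °C; then angelic anhydride, −78 → 0 °C
Reagents that add atoms: angelic anhydride, C/C=C(/C)C(=O)OC(=O)/C(C)=C\C
Why: O-Acylation of the tertiary alkoxide 16 with the anhydride, under amine-free, non-nucleophilic conditions that should avoid Z→E isomerisation to the tiglate.

**Step 8**
Reactants: 17 (3S,4S,5S)-4-(1,3-dithian-2-yl)-3-methyl-5-[(1S,2R,5S)-menthyloxy]-2-oxooxolan-3-yl (2Z)-2-methylbut-2-enoate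
Product: 18 (3S,4R,5S)-4-formyl-3-methyl-5-[(1S,2R,5S)-menthyloxy]-2-oxooxolan-3-yl (2Z)-2-methylbut-2-enoate
Conditions: PhI(O2CCF3)2, NaHCO3, MeCN/H2O (9:1), 0 °C
Reagents that add atoms: water, O
Why: Oxidative dethioacetalisation with a hypervalent iodine reagent under buffered conditions should release the aldehyde without touching the pseudo-ester acetal or the angelate; C7 should hold its configuration because the trans arrangement is the more stable one.

**Step 9**
Reactants: 18 (3S,4R,5S)-4-formyl-3-methyl-5-[(1S,2R,5S)-menthyloxy]-2-oxooxolan-3-yl (2Z)-2-methylbut-2-enoate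
Product: 19 (2S,3S,4S)-4-methyl-4-{[(2Z)-2-methylbut-2-enoyl]oxy}-2-[(1S,2R,5S)-menthyloxy]-5-oxooxolane-3-carboxylic acid
Conditions: NaClO2, NaH2PO4, 2-methylbut-2-ene, t-BuOH/H2O, 0 °C → rt
Reagents that add atoms: sodium chlorite, [Na+].[O-]Cl=O
Why: Pinnick oxidation converts the aldehyde into the acid under mildly acidic conditions, the alkene scavenger protecting the angelate double bond from hypochlorite.

**Step 10**
Reactants: 19 (2S,3S,4S)-4-methyl-4-{[(2Z)-2-methylbut-2-enoyl]oxy}-2-[(1S,2R,5S)-menthyloxy]-5-oxooxolane-3-carboxylic acid; 5 1,5-bis(trimethylsilyl)-2,4-dimethylpenta-1,3-diene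
Product: 22 (3S,3aR,7R,7aS)-3,6-dimethyl-2,4-dioxo-7-(prop-1-en-2-yl)-2,3,3a,4,7,7a-hexahydro-1-benzofuran-3-yl (2Z)-2-methylbut-2-enoate (cis-fused), via acid chloride 20 (not isolated), via α-silyl dienyl ketone 21 (not isolated)
Conditions: 1-chloro-N,N,2-trimethylprop-1-en-1-amine, CH2Cl2, 0 °C; then 5, TiCl4, 2,6-di-tert-butyl-4-methylpyridine, CH2Cl2, −78 → −20 °C; NaHCO3 (aq.)
Reagents that add atoms: none
Why: Proposed new method: the TiCl4-activated acid chloride 20 should acylate the silyl diene 5 at its terminus C9 (SE2'' with loss of the allylic silyl group as Me3SiCl) to give 21, an allylsilane whose γ-carbon is C5; TiCl4 then ionises the pseudo-ester acetal of 21 at C6 (loss of menthoxide), and C5 attacks the cationic C6 with loss of the second silyl group, which leaves the new double bond at C9=C10 in conjugation with the C8 ketone. The closest known reaction types are the Friedel–Crafts acylation of allyl- and pentadienylsilanes, the Lewis-acid substitution of γ-alkoxy-γ-lactones by allylsilanes, and [3+3] annulations of 1,3-bis-silyl nucleophiles with 1,3-dielectrophiles. The cyclohexenone ring closes in a 6-exo-trig mode at the oxocarbenium carbon (the C=O+ bond stays outside the new ring), with the allylsilane reacting in the SE2' sense and its double bond ending inside the ring. C6 is set by the tether from C7 (attack on the face cis to the C7–C8 bond, hence the cis ring fusion); C5 is set by a chair-like transition state that keeps the 2-propenyl group on the convex face, trans to O6; C7 and C11 are carried over from 19. The step needs C9-before-C5 chemoselectivity and terminal rather than internal regioselectivity in the acylation: the acid chloride reacts at −78 °C, well before the acetal ionises, and C9 is the only carbon activated both as pentadienylsilane terminus and as vinylsilane ipso carbon, while its silyl group afterwards fixes the position of the new double bond.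

**Step 11**
Reactants: 22 (3S,3aR,7R,7aS)-3,6-dimethyl-2,4-dioxo-7-(prop-1-en-2-yl)-2,3,3a,4,7,7a-hexahydro-1-benzofuran-3-yl (2Z)-2-methylbut-2-enoate
Product: 24 (3S,3aR,6R,7R,7aS)-6-ethenyl-3,6-dimethyl-2,4-dioxo-7-(prop-1-en-2-yl)octahydro-1-benzofuran-3-yl (2Z)-2-methylbut-2-enoate, via silyl enol ether 23 (not isolated)
Conditions: CH2=CHMgBr, CuBr·SMe2 (cat.), Me3SiCl, DMPU, THF, −78 °C; then 1 M HCl (aq.), 0 °C
Reagents that add atoms: vinylmagnesium bromide, C=C[Mg]Br
Why: Copper-catalysed, Me3SiCl-accelerated conjugate addition: the vinyl group should add to C10 anti to the 2-propenyl group on the adjacent C5 (held pseudoaxial by allylic strain with the C10 methyl), giving the quaternary centre with vinyl trans to the C5 substituent; the enol silane 23 is hydrolysed on work-up.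

**Step 12**
Reactants: 24 (3S,3aR,6R,7R,7aS)-6-ethenyl-3,6-dimethyl-2,4-dioxo-7-(prop-1-en-2-yl)octahydro-1-benzofuran-3-yl (2Z)-2-methylbut-2-enoate
Product: 25 (3S,3aR,4R,6R,7R,7aS)-6-ethenyl-4-hydroxy-3,6-dimethyl-2-oxo-7-(prop-1-en-2-yl)octahydro-1-benzofuran-3-yl (2Z)-2-methylbut-2-enoate (8α-alcohol)
Conditions: NaBH4, CeCl3·7H2O, MeOH, −40 °C
Reagents that add atoms: none
Why: Luche-type borohydride reduction: hydride should be delivered to the convex β-face of the cis-fused bicycle, anti to the lactone ring and its inward-pointing C11 methyl, giving the 8α-alcohol (OH cis to the C7–C11 bond); lactone, angelate and alkenes should be inert.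

**Step 13**
Reactants: 25 (3S,3aR,4R,6R,7R,7aS)-6-ethenyl-4-hydroxy-3,6-dimethyl-2-oxo-7-(prop-1-en-2-yl)octahydro-1-benzofuran-3-yl (2Z)-2-methylbut-2-enoate
Product: 26 (3S,3aR,4S,6R,7R,7aS)-4-(acetyloxy)-6-ethenyl-3,6-dimethyl-2-oxo-7-(prop-1-en-2-yl)octahydro-1-benzofuran-3-yl (2Z)-2-methylbut-2-enoate (target CNP0140071.1)
Conditions: AcOH, PPh3, DIAD, toluene, 0 °C → rt
Reagents that add atoms: acetic acid, CC(=O)O
Why: Mitsunobu esterification: acetate should displace the phosphorus-activated C8 oxygen by SN2 from the convex face, inverting C8 to the 8β-acetate of the target; the tertiary angelate and the lactone are not affected.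

**Compound list**
1 | 2,4-dimethylpenta-1,3-diene | C=C(C)C=C(C)C | starting material
2 | (2,4-dimethylpentadienyl)potassium | [K+].[CH2-]C(C)=CC(C)=C | intermediate
3 | trimethyl(2,4-dimethylpenta-2,4-dien-1-yl)silane (double-bond isomers) | C=C(C)C=C(C)C[Si](C)(C)C | intermediate
4 | [2,4-dimethyl-1-(trimethylsilyl)pentadienyl]potassium | [K+].C[Si](C)(C)[CH-]C(C)=CC(C)=C | intermediate
5 | 1,5-bis(trimethylsilyl)-2,4-dimethylpenta-1,3-diene (geometrical isomers) | C[Si](C)(C)C=C(C)C=C(C)C[Si](C)(C)C | intermediate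
6 | furfural (furan-2-carbaldehyde) | O=Cc1ccco1 | starting material
7 | 5-hydroxyfuran-2(5H)-one (racemic) | O=C1OC(O)C=C1 | intermediate
8 | (+)-menthol, (1S,2R,5S)-5-methyl-2-(propan-2-yl)cyclohexan-1-ol | C[C@H]1CC[C@@H]([C@H](C1)O)C(C)C | starting material
9 | (5S)-5-{[(1S,2R,5S)-5-methyl-2-(propan-2-yl)cyclohexyl]oxy}furan-2(5H)-one | O=C1O[C@H](O[C@H]2C[C@@H](C)CC[C@@H]2C(C)C)C=C1 | intermediate
10 | 1,3-dithiane | C1CSCSC1 | starting material
11 | 2-lithio-1,3-dithiane | [Li]C1SCCCS1 | intermediate
12 | lithium enolate of the 4,5-trans conjugate adduct (dithianyl at C7 anti to menthyloxy at C6) | [Li]OC1=C[C@H](C2SCCCS2)[C@@H](O[C@H]2C[C@@H](C)CC[C@@H]2C(C)C)O1 | intermediate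
13 | (3S,4S,5S)-4-(1,3-dithian-2-yl)-3-methyl-5-[(1S,2R,5S)-menthyloxy]oxolan-2-one (all-trans) | O=C1O[C@H](O[C@H]2C[C@@H](C)CC[C@@H]2C(C)C)[C@@H](C2SCCCS2)[C@@H]1C | intermediate
14 | potassium enolate of 13 | [K]OC1=C(C)[C@H](C2SCCCS2)[C@@H](O[C@H]2C[C@@H](C)CC[C@@H]2C(C)C)O1 | intermediate
15 | (3S,4S,5S)-4-(1,3-dithian-2-yl)-3-hydroxy-3-methyl-5-[(1S,2R,5S)-menthyloxy]oxolan-2-one (OH trans to dithianyl) | O=C1O[C@H](O[C@H]2C[C@@H](C)CC[C@@H]2C(C)C)[C@@H](C2SCCCS2)[C@]1(C)O | intermediate
16 | lithium alkoxide of 15 | O=C1O[C@H](O[C@H]2C[C@@H](C)CC[C@@H]2C(C)C)[C@@H](C2SCCCS2)[C@]1(C)O[Li] | intermediate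
17 | (3S,4S,5S)-4-(1,3-dithian-2-yl)-3-methyl-5-[(1S,2R,5S)-menthyloxy]-2-oxooxolan-3-yl (2Z)-2-methylbut-2-enoate | O=C1O[C@H](O[C@H]2C[C@@H](C)CC[C@@H]2C(C)C)[C@@H](C2SCCCS2)[C@]1(C)OC(=O)/C(C)=C\C | intermediate
18 | (3S,4R,5S)-4-formyl-3-methyl-5-[(1S,2R,5S)-menthyloxy]-2-oxooxolan-3-yl (2Z)-2-methylbut-2-enoate | O=C1O[C@H](O[C@H]2C[C@@H](C)CC[C@@H]2C(C)C)[C@@H](C=O)[C@]1(C)OC(=O)/C(C)=C\C | intermediate
19 | (2S,3S,4S)-4-methyl-4-{[(2Z)-2-methylbut-2-enoyl]oxy}-2-[(1S,2R,5S)-menthyloxy]-5-oxooxolane-3-carboxylic acid | O=C1O[C@H](O[C@H]2C[C@@H](C)CC[C@@H]2C(C)C)[C@@H](C(=O)O)[C@]1(C)OC(=O)/C(C)=C\C | intermediate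
20 | acid chloride of 19 (C8 carbonyl chloride) | O=C1O[C@H](O[C@H]2C[C@@H](C)CC[C@@H]2C(C)C)[C@@H](C(=O)Cl)[C@]1(C)OC(=O)/C(C)=C\C | intermediate
21 | 4-[3,5-dimethyl-2-(trimethylsilyl)hexa-3,5-dienoyl] lactone (C7, C11, C6 as in 19; mixture at the silyl-bearing carbon and at the 3,4-double bond) | O=C1O[C@H](O[C@H]2C[C@@H](C)CC[C@@H]2C(C)C)[C@@H](C(=O)C([Si](C)(C)C)C(C)=CC(C)=C)[C@]1(C)OC(=O)/C(C)=C\C | intermediate
22 | (3S,3aR,7R,7aS)-3,6-dimethyl-2,4-dioxo-7-(prop-1-en-2-yl)-2,3,3a,4,7,7a-hexahydro-1-benzofuran-3-yl (2Z)-2-methylbut-2-enoate | CC1=CC(=O)[C@@H]2[C@@H](OC(=O)[C@@]2(C)OC(=O)/C(C)=C\C)[C@@H]1C(=C)C | intermediate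
23 | trimethylsilyl enol ether of 24 (C8–OSiMe3, C8=C9; vinyl at C10 trans to the C5 2-propenyl group) | C=C[C@@]1(C)C=C(O[Si](C)(C)C)[C@@H]2[C@@H](OC(=O)[C@@]2(C)OC(=O)/C(C)=C\C)[C@@H]1C(=C)C | intermediate
24 | (3S,3aR,6R,7R,7aS)-6-ethenyl-3,6-dimethyl-2,4-dioxo-7-(prop-1-en-2-yl)octahydro-1-benzofuran-3-yl (2Z)-2-methylbut-2-enoate | C=C[C@@]1(C)CC(=O)[C@@H]2[C@@H](OC(=O)[C@@]2(C)OC(=O)/C(C)=C\C)[C@@H]1C(=C)C | intermediate
25 | (3S,3aR,4R,6R,7R,7aS)-6-ethenyl-4-hydroxy-3,6-dimethyl-2-oxo-7-(prop-1-en-2-yl)octahydro-1-benzofuran-3-yl (2Z)-2-methylbut-2-enoate | C=C[C@@]1(C)C[C@@H](O)[C@@H]2[C@@H](OC(=O)[C@@]2(C)OC(=O)/C(C)=C\C)[C@@H]1C(=C)C | intermediate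
26 | (3S,3aR,4S,6R,7R,7aS)-4-(acetyloxy)-6-ethenyl-3,6-dimethyl-2-oxo-7-(prop-1-en-2-yl)octahydro-1-benzofuran-3-yl (2Z)-2-methylbut-2-enoate | C=C[C@@]1(C)C[C@H](OC(C)=O)[C@@H]2[C@@H](OC(=O)[C@@]2(C)OC(=O)/C(C)=C\C)[C@@H]1C(=C)C | target

**Totals**
Total step count: 13. Longest linear sequence: 11 steps (steps 3 to 13); steps 1 and 2 form the short branch that joins at step 10.

**Steps most likely to fail**

Step 10 (proposed new method). The acylation may occur at the internal carbon of the silyl diene, the silyl groups may be lost by protonation before ring closure, or menthol may be eliminated across C6–C7 instead of C5 bonding to C6. The fallback makes the two bonds one after the other with known reactions; it sets out from acid 19 and mono-silane 3 and returns at enone 22. The acid chloride from 19 (same chloroenamine) and 3 with TiCl4 at −78 °C should give, by Friedel–Crafts acylation of the pentadienylsilane at its terminus, the skipped dienyl ketone F1. Me3SiOTf/Et3N should then enolise F1 towards C9 to the conjugated silyl trienol ether F2. Catalytic Me3SiOTf at −78 °C should ionise the acetal and close the ring by an intramolecular vinylogous Mukaiyama addition of C5 to C6, giving 22.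

Step 11. 1,2-Addition to the ketone or deprotonation at C5 may compete with transfer of the vinyl group to the hindered β-carbon. The fallback uses a slim, non-basic alkynyl nucleophile and a later partial reduction; it sets out from 22 and returns at 24. Et2AlC≡CSiMe3 with zerovalent nickel generated from Ni(acac)2 and i-Bu2AlH (conjugate alkynylation of an s-trans enone) should give the β-alkynyl ketone F3. Bu4NF buffered with AcOH should remove the silyl group to give the terminal alkyne F4. Semi-hydrogenation (H2, Pd/CaCO3 poisoned with Pb(OAc)2, quinoline) should then give 24.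

Step 13. The concave 8α-alcohol may not be activated by the bulky phosphonium reagent, or elimination may outrun substitution. The fallback separates activation from displacement; it sets out from 25 and returns at 26. MsCl/Et3N should give the mesylate F5, and CsOAc with 18-crown-6 in toluene at 90 °C should displace it with inversion to give 26.

**Further compounds**
F1 | step 10 | 4-(3,5-dimethylhexa-3,5-dienoyl) lactone (C6, C7, C11 as in 19) | O=C1O[C@H](O[C@H]2C[C@@H](C)CC[C@@H]2C(C)C)[C@@H](C(=O)CC(C)=CC(C)=C)[C@]1(C)OC(=O)/C(C)=C\C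
F2 | step 10 | trimethylsilyl trienol ether of F1 (C8–OSiMe3, C8=C9) | O=C1O[C@H](O[C@H]2C[C@@H](C)CC[C@@H]2C(C)C)[C@@H](C(O[Si](C)(C)C)=CC(C)=CC(C)=C)[C@]1(C)OC(=O)/C(C)=C\C
F3 | step 11 | C10 (trimethylsilyl)ethynyl analogue of 24 | C[Si](C)(C)C#C[C@@]1(C)CC(=O)[C@@H]2[C@@H](OC(=O)[C@@]2(C)OC(=O)/C(C)=C\C)[C@@H]1C(=C)C
F4 | step 11 | C10 ethynyl analogue of 24 | C#C[C@@]1(C)CC(=O)[C@@H]2[C@@H](OC(=O)[C@@]2(C)OC(=O)/C(C)=C\C)[C@@H]1C(=C)C
F5 | step 13 | 8α-methanesulfonate of 25 | C=C[C@@]1(C)C[C@@H](OS(C)(=O)=O)[C@@H]2[C@@H](OC(=O)[C@@]2(C)OC(=O)/C(C)=C\C)[C@@H]1C(=C)C
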